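The route rests on cutting ring A at C2–C3 and C5–C6. Ring A bears oxygen on C3, C4 and C5 and its quaternary side chain on C1, para to C4. This is the imprint of a 1,3-dioxygenated acetone (C3–C4–C5) joined to a 2-substituted malonaldehyde (C2–C1–C6). Because the C5 oxygen is the diaryl ether oxygen, hanging ring B on the acetone lets one base-mediated [3+3] condensation build ring A, unveil the C4 phenol and unite both halves. The partners are an (S)-configured aryloxy(methoxymethoxy)acetone and an (R)-configured 2-tert-alkyl-3-(dimethylamino)acrolein. Each is made from (2E,6E)-farnesol by a copper-catalysed enantioselective SN2′ substitution, of opposite facial sense.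

Key step: step 12

Shorthand: "nerolidyl" = (6E)-3,7,11-trimethyldodeca-1,6,10-trien-3-yl, i.e. C(CH3)(CH=CH2)CH2CH2CH=C(CH3)CH2CH2CH=C(CH3)2. The descriptor in front gives the configuration at its C3.

Assumption: for each chiral NHC–copper catalyst the ligand enantiomer that gives the drawn configuration is used. The sense is checked once by oxidising a sample of the tertiary allylboronate to nerolidol of known configuration. (Methoxymethoxy)benzene and racemic glycidol are taken as catalogue chemicals.

Step 1
Reactants: 1 (2E,6E)-farnesol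
Product: 2 (2E,6E)-farnesyl methyl carbonate
Conditions: ClCO2Me, pyridine, CH2Cl2, 0 °C
Reagents that add atoms: methyl chloroformate COC(=O)Cl
Why: O-acylation of a primary allylic alcohol with a chloroformate installs the leaving group for copper–boryl allylic substitution and leaves both alkene geometries untouched.

Step 2
Reactants: 2 (2E,6E)-farnesyl methyl carbonate
Product: 3 (S)-nerolidyl pinacol boronate
Conditions: B2pin2, CuCl (5 mol %), chiral unsymmetrical N,N′-diaryl imidazolinium tetrafluoroborate from 1,2-diphenylethylenediamine (NHC precursor, 5 mol %), NaOMe (30 mol %), DME, −30 °C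
Reagents that add atoms: bis(pinacolato)diboron CC1(C)OB(OC1(C)C)B1OC(C)(C)C(C)(C)O1
Why: Copper-catalysed enantioselective SN2′ boryl substitution of an (E)-trisubstituted allylic carbonate is a known route to allylboronates with a fully substituted boron-bearing carbon; the chiral NHC on the Cu–Bpin species should steer boron to the Re face of C3 (C2 > C4 > CH3) and so set the centre that ends up on ring A.

Step 3
Reactants: 3 (S)-nerolidyl pinacol boronate
Product: 5 2-[(2R,5E)-2-ethenyl-2,6,10-trimethylundeca-5,9-dien-1-yl]-4,4,5,5-tetramethyl-1,3,2-dioxaborolane, via lithium chloromethyl boronate complex 4 (not isolated)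
Conditions: BrCH2Cl, nBuLi, Et2O, −78 °C → rt
Reagents that add atoms: bromochloromethane ClCBr
Why: In this Matteson homologation LiCH2Cl, made in the presence of 3, is trapped on boron and the tertiary carbon migrates with retention on warming, by which time excess carbenoid has decayed, so one CH2 is inserted and the descriptor changes only through the priority rules.

Step 4
Reactants: 5 2-[(2R,5E)-2-ethenyl-2,6,10-trimethylundeca-5,9-dien-1-yl]-4,4,5,5-tetramethyl-1,3,2-dioxaborolane
Product: 8 (3S,6E)-3-ethenyl-3,7,11-trimethyldodeca-6,10-dienal, via lithium dichloromethyl boronate complex 6 (not isolated), via alpha-chloroboronic ester 7 (not isolated)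
Conditions: CH2Cl2, LDA, THF, −78 °C → rt; then 30% H2O2, pH 8 phosphate buffer, 0 °C
Reagents that add atoms: dichloromethane ClCCl; hydrogen peroxide OO
Why: Matteson homologation with LiCHCl2 followed by buffered peroxide oxidation of the α-chloroboronic ester is a known one-flask passage from a primary boronic ester to the next higher aldehyde; the CHCl centre forms without control and is erased, and the quaternary centre and the isolated alkenes are spectators.

Step 5
Reactants: 8 (3S,6E)-3-ethenyl-3,7,11-trimethyldodeca-6,10-dienal; 9 tert-butoxybis(dimethylamino)methane (Bredereck's reagent)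
Product: 10 (2Z,3R,6E)-2-[(dimethylamino)methylidene]-3-ethenyl-3,7,11-trimethyldodeca-6,10-dienal
Conditions: 9 (1.5 equiv), toluene, 70 °C
Reagents that add atoms: none
Why: In this aminomethylenation of a CH-acidic carbonyl compound with Bredereck's reagent, tert-butoxide released from 9 enolises the aldehyde, the formamidinium ion is attacked at carbon and dimethylamine is lost; the neopentyl-type α-carbon disfavours self-aldol, and the quaternary centre carries no acidic hydrogen.

Step 6
Reactants: 1 (2E,6E)-farnesol
Product: 11 (2E,6E)-farnesyl diethyl phosphate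
Conditions: ClP(O)(OEt)2, Et3N, DMAP (cat.), CH2Cl2, 0 °C
Reagents that add atoms: diethyl chlorophosphate CCOP(=O)(Cl)OCC
Why: O-phosphorylation of the primary allylic alcohol gives the Lewis-basic leaving group that copper-catalysed allylic arylation with aluminium reagents requires.

Step 7
Reactants: 12 (methoxymethoxy)benzene; 11 (2E,6E)-farnesyl diethyl phosphate
Product: 15 1-(methoxymethoxy)-2-[(S)-nerolidyl]benzene, via 2-(methoxymethoxy)phenyllithium 13 (not isolated), via diethyl[2-(methoxymethoxy)phenyl]aluminium 14 (not isolated)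
Conditions: 12, nBuLi, THF, 0 °C → rt; Et2AlCl, −78 °C → rt; then 11, CuCl2·2H2O (2 mol %), chiral sulfonate-bridged bidentate NHC supplied as its silver carbene (from the imidazolinium sulfonate and Ag2O, 1 mol %), THF, −30 °C
Reagents that add atoms: none
Why: Directed ortho-metalation, transmetalation and copper-catalysed enantioselective SN2′ allylic arylation of an (E)-trisubstituted allylic phosphate with an aryl(diethyl)aluminium reagent form a known route to vinyl-bearing aryl/methyl/alkyl quaternary centres; the sulfonate-bridged NHC organises the aluminium-bound phosphate and should deliver the aryl group (in preference to ethyl) to the Si face of C3, which sets the (S) centre of ring B.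

Step 8
Reactants: 15 1-(methoxymethoxy)-2-[(S)-nerolidyl]benzene
Product: 18 2-(methoxymethoxy)-3-[(S)-nerolidyl]phenol, via ring B aryllithium 16 (not isolated), via lithium aryltrimethoxyborate 17 (not isolated)
Conditions: nBuLi, THF, 0 °C; B(OMe)3, −78 °C → rt; 30% H2O2, aq NaOH, 0 °C
Reagents that add atoms: hydrogen peroxide OO
Why: This is directed ortho-metalation, borylation and peroxide oxidation (aryl C–H to phenol); the MOM group, turned away from its tert-alkyl neighbour, guides lithium to the only free ortho position, and the boron-to-oxygen shift installs the oxygen that becomes the diaryl ether oxygen.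

Step 9
Reactants: 19 (±)-glycidol
Product: 20 (±)-2-[(methoxymethoxy)methyl]oxirane
Conditions: MOMCl, iPr2NEt, CH2Cl2, 0 °C → rt
Reagents that add atoms: chloromethyl methyl ether COCCl
Why: Standard MOM acetal protection of a primary alcohol under amine base leaves the epoxide intact.

Step 10
Reactants: 18 2-(methoxymethoxy)-3-[(S)-nerolidyl]phenol; 20 (±)-2-[(methoxymethoxy)methyl]oxirane
Product: 21 1-(methoxymethoxy)-3-{2-(methoxymethoxy)-3-[(S)-nerolidyl]phenoxy}propan-2-ol (both carbinol epimers)
Conditions: 20 (1.3 equiv), Cs2CO3 (20 mol %), DMF, 80 °C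
Reagents that add atoms: none
Why: Base-catalysed phenolysis of a terminal epoxide proceeds by SN2 attack at the unsubstituted carbon; the carbinol centre forms as both epimers because 20 is racemic, which is harmless since step 11 removes it.

Step 11
Reactants: 21 1-(methoxymethoxy)-3-{2-(methoxymethoxy)-3-[(S)-nerolidyl]phenoxy}propan-2-ol
Product: 22 1-(methoxymethoxy)-3-{2-(methoxymethoxy)-3-[(S)-nerolidyl]phenoxy}propan-2-one
Conditions: Dess–Martin periodinane, CH2Cl2, 0 °C → rt
Reagents that add atoms: none
Why: Dess–Martin oxidation of a secondary alcohol runs under near-neutral conditions that spare the MOM acetals, the electron-rich arene and all alkenes.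

Step 12
Reactants: 22 1-(methoxymethoxy)-3-{2-(methoxymethoxy)-3-[(S)-nerolidyl]phenoxy}propan-2-one; 10 (2Z,3R,6E)-2-[(dimethylamino)methylidene]-3-ethenyl-3,7,11-trimethyldodeca-6,10-dienal
Product: 24 2-(methoxymethoxy)-6-{2-(methoxymethoxy)-3-[(S)-nerolidyl]phenoxy}-4-[(R)-nerolidyl]phenol, via dienaminone 23 (not isolated)
Conditions: KOtBu (3 equiv), THF–tBuOH (10:1), degassed, Ar; 22 added over 2 h to 10 (1.3 equiv) at 0 °C, then 60 °C; aq NH4Cl
Reagents that add atoms: none
Why: Proposed new method: the potassium enolate of 22 should add to the formyl carbon of 10, the enamine nitrogen then helps to expel hydroxide and gives dienaminone 23 (the isomer formed through the other α-carbon converges on the same ring), and deprotonation of the remaining α-CH2 gives an amino-trienolate that forms the second ring bond, loses dimethylamine by a vinylogous E1cB step and tautomerises to the C4 phenoxide. The closest known reaction type is the base-mediated [3+3] phenol synthesis from ketones with two α-CH2 groups and malonaldehyde surrogates (sodium nitromalonaldehyde, 2-substituted vinamidinium salts, 3-aminoacroleins); what is new is the pairing of an α,α′-dioxygenated ketone with a tert-alkyl-substituted acceptor. Ring A closes by disrotatory 6π electrocyclisation of the trienolate (formally 6-endo-trig), because enolisation switches off the vinylogous amide as a plain acceptor; the bulky C1 substituent favours the s-cis arrangement about C6–C1 and the push–pull double bonds of 23 isomerise readily, so the closing geometry is within reach. No stereocentre is formed, and both quaternary centres lack an adjacent acidic hydrogen and pass through unchanged. The selectivity needed is cross-condensation over self-aldol of 22: 10 cannot enolise and acts only as acceptor, 22 is kept dilute by slow addition into excess 10, the aldol steps are reversible with tBuOH shuttling protons, and aromatisation drains the equilibria irreversibly. Which α-carbon reacts first is immaterial, since each becomes a ring atom and the three-carbon acceptor has equivalent termini once oxygen and nitrogen are lost.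

Step 13
Reactants: 24 2-(methoxymethoxy)-6-{2-(methoxymethoxy)-3-[(S)-nerolidyl]phenoxy}-4-[(R)-nerolidyl]phenol
Product: 25 3-{2-hydroxy-3-[(S)-nerolidyl]phenoxy}-5-[(R)-nerolidyl]benzene-1,2-diol (CNP0325484.1)
Conditions: HCl (0.3 M in MeOH), Ar, 40 °C
Reagents that add atoms: none
Why: Acid-catalysed transacetalisation of aryl MOM ethers to methanol should free both phenols under dilute acid that trisubstituted and vinyl alkenes of prenylated phenols tolerate; argon protects the oxidation-prone catechol.

Compound list
1 | (2E,6E)-farnesol | OC/C=C(\C)CC/C=C(\C)CCC=C(C)C | starting material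
2 | (2E,6E)-farnesyl methyl carbonate | COC(=O)OC/C=C(\C)CC/C=C(\C)CCC=C(C)C | intermediate
3 | (S)-nerolidyl pinacol boronate | C=C[C@@](C)(CC/C=C(\C)CCC=C(C)C)B1OC(C)(C)C(C)(C)O1 | intermediate
4 | lithium (chloromethyl)[(S)-nerolidyl](pinacolato)borate | [Li+].C=C[C@@](C)(CC/C=C(\C)CCC=C(C)C)[B-]1(CCl)OC(C)(C)C(C)(C)O1 | intermediate
5 | 2-[(2R,5E)-2-ethenyl-2,6,10-trimethylundeca-5,9-dien-1-yl]-4,4,5,5-tetramethyl-1,3,2-dioxaborolane | C=C[C@@](C)(CC/C=C(\C)CCC=C(C)C)CB1OC(C)(C)C(C)(C)O1 | intermediate
6 | lithium (dichloromethyl)[(2R,5E)-2-ethenyl-2,6,10-trimethylundeca-5,9-dien-1-yl](pinacolato)borate | [Li+].C=C[C@@](C)(CC/C=C(\C)CCC=C(C)C)C[B-]1(C(Cl)Cl)OC(C)(C)C(C)(C)O1 | intermediate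
7 | 2-[(3S,6E)-1-chloro-3-ethenyl-3,7,11-trimethyldodeca-6,10-dien-1-yl]-4,4,5,5-tetramethyl-1,3,2-dioxaborolane (C1 epimers) | C=C[C@@](C)(CC/C=C(\C)CCC=C(C)C)CC(Cl)B1OC(C)(C)C(C)(C)O1 | intermediate
8 | (3S,6E)-3-ethenyl-3,7,11-trimethyldodeca-6,10-dienal | C=C[C@@](C)(CC/C=C(\C)CCC=C(C)C)CC=O | intermediate
9 | tert-butoxybis(dimethylamino)methane | CN(C)C(OC(C)(C)C)N(C)C | starting material
10 | (2Z,3R,6E)-2-[(dimethylamino)methylidene]-3-ethenyl-3,7,11-trimethyldodeca-6,10-dienal | C=C[C@@](C)(CC/C=C(\C)CCC=C(C)C)/C(C=O)=C/N(C)C | intermediate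
11 | (2E,6E)-farnesyl diethyl phosphate | CCOP(=O)(OCC)OC/C=C(\C)CC/C=C(\C)CCC=C(C)C | intermediate
12 | (methoxymethoxy)benzene | COCOc1ccccc1 | starting material
13 | 2-(methoxymethoxy)phenyllithium | [Li]c1ccccc1OCOC | intermediate
14 | diethyl[2-(methoxymethoxy)phenyl]aluminium | CC[Al](CC)c1ccccc1OCOC | intermediate
15 | 1-(methoxymethoxy)-2-[(S)-nerolidyl]benzene | COCOc1ccccc1[C@](C)(C=C)CC/C=C(\C)CCC=C(C)C | intermediate
16 | 2-(methoxymethoxy)-3-[(S)-nerolidyl]phenyllithium | [Li]c1cccc([C@](C)(C=C)CC/C=C(\C)CCC=C(C)C)c1OCOC | intermediate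
17 | lithium trimethoxy{2-(methoxymethoxy)-3-[(S)-nerolidyl]phenyl}borate | [Li+].CO[B-](OC)(OC)c1cccc([C@](C)(C=C)CC/C=C(\C)CCC=C(C)C)c1OCOC | intermediate
18 | 2-(methoxymethoxy)-3-[(S)-nerolidyl]phenol | Oc1cccc([C@](C)(C=C)CC/C=C(\C)CCC=C(C)C)c1OCOC | intermediate
19 | (±)-glycidol | OCC1CO1 | starting material
20 | (±)-2-[(methoxymethoxy)methyl]oxirane | COCOCC1CO1 | intermediate
21 | 1-(methoxymethoxy)-3-{2-(methoxymethoxy)-3-[(S)-nerolidyl]phenoxy}propan-2-ol (carbinol epimers) | COCOCC(O)COc1cccc([C@](C)(C=C)CC/C=C(\C)CCC=C(C)C)c1OCOC | intermediate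
22 | 1-(methoxymethoxy)-3-{2-(methoxymethoxy)-3-[(S)-nerolidyl]phenoxy}propan-2-one | COCOCC(=O)COc1cccc([C@](C)(C=C)CC/C=C(\C)CCC=C(C)C)c1OCOC | intermediate
23 | (3E,5E)-6-(dimethylamino)-1-(methoxymethoxy)-3-{2-(methoxymethoxy)-3-[(S)-nerolidyl]phenoxy}-5-[(R)-nerolidyl]hexa-3,5-dien-2-one | COCOCC(=O)/C(Oc1cccc([C@](C)(C=C)CC/C=C(\C)CCC=C(C)C)c1OCOC)=C\C(=C/N(C)C)[C@@](C)(C=C)CC/C=C(\C)CCC=C(C)C | intermediate
24 | 2-(methoxymethoxy)-6-{2-(methoxymethoxy)-3-[(S)-nerolidyl]phenoxy}-4-[(R)-nerolidyl]phenol | C=C[C@@](C)(CC/C=C(\C)CCC=C(C)C)c1cc(OCOC)c(O)c(Oc2cccc([C@](C)(C=C)CC/C=C(\C)CCC=C(C)C)c2OCOC)c1 | intermediate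
25 | 3-{2-hydroxy-3-[(S)-nerolidyl]phenoxy}-5-[(R)-nerolidyl]benzene-1,2-diol (CNP0325484.1) | C=C[C@@](C)(CC/C=C(\C)CCC=C(C)C)c1cc(O)c(O)c(Oc2cccc([C@](C)(C=C)CC/C=C(\C)CCC=C(C)C)c2O)c1 | target

Total step count: 13.

Longest linear sequence: 7 steps (1 → 11 → 15 → 18 → 21 → 22 → 24 → 25). The branch 1 → 2 → 3 → 5 → 8 → 10 → 24 → 25 is equally long.

The two centres are remote from each other, so stereoisomers arising from imperfect enantioselection should not be separable after step 12. The enantiopurity of 8 and 18 should therefore be assayed, and if necessary upgraded on a chiral phase, before the union.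

Steps most likely to fail

Step 12 (key step).
- Risk: self-aldol of the ketone or loss of aryloxide from its enolate may outrun attack on the hindered vinylogous amide. The sequence may also stall after the first C–C bond, because the amino group points inward and slows ring closure.
- Fallback: known copper-mediated diaryl ether chemistry. It sets out from 11 and 18 and rejoins the route at 25. 4-Bromocatechol is protected (MOMCl, iPr2NEt) as 4-bromo-1,2-bis(methoxymethoxy)benzene F1. Bromine–lithium exchange (nBuLi), Et2AlCl and the SN2′ arylation of 11 as in step 7, but with the mirror-image NHC, give 1,2-bis(methoxymethoxy)-4-[(R)-nerolidyl]benzene F2. MOM-directed ortho-lithiation can only occur at the ortho position remote from the tert-alkyl group; B(OMe)3 and mild hydrolysis then give {2,3-bis(methoxymethoxy)-5-[(R)-nerolidyl]phenyl}boronic acid F3. Chan–Lam coupling of F3 with 18 (Cu(OAc)2, pyridine, 4 Å sieves, air, CH2Cl2, rt) gives the tris-MOM diaryl ether F4. The conditions of step 13 convert F4 into 25.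

Step 7.
- Risk: chelation of aluminium by the ortho MOM oxygen may slow aryl transfer to copper. That would allow ethyl transfer, SN2 attack or poor facial selectivity.
- Fallback: stereospecific boron chemistry in place of allylic substitution. It sets out from 12 (through 13) and rejoins at 15. Acylation of 13 with N-methoxy-N-methylacetamide gives 1-[2-(methoxymethoxy)phenyl]ethanone F5. Noyori asymmetric transfer hydrogenation (RuCl[(S,S)-TsDPEN](p-cymene), HCO2H–Et3N) gives (S)-1-[2-(methoxymethoxy)phenyl]ethanol F6. Carbamoylation (iPr2NCOCl, NaH, THF) gives (S)-1-[2-(methoxymethoxy)phenyl]ethyl N,N-diisopropylcarbamate F7. Geranyl bromide and CH2(Bpin)2 with NaOtBu (deborylative alkylation) give (E)-homogeranyl pinacol boronate F8. Lithiation–borylation (F7, sBuLi, Et2O, −78 °C, then F8, then warming) gives the tertiary benzylic boronic ester F9; borylation proceeds with retention and the 1,2-migration is stereospecific. Zweifel olefination (vinylmagnesium bromide, then iodine, then NaOMe) replaces boron by vinyl with retention and delivers 15.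

Step 5.
- Risk: slow C-formylation at the neopentyl-type α-carbon may let plain enamine formation or aldehyde condensation take over.
- Fallback: electrophilic formylation of a preformed enamine. It sets out from 8 and rejoins at 10. Condensation of 8 with Me2NH (THF, 4 Å sieves) gives (1E,3R,6E)-3-ethenyl-N,N,3,7,11-pentamethyldodeca-1,6,10-trien-1-amine F10. Vilsmeier–Arnold formylation with preformed (chloromethylene)dimethyliminium chloride and Et3N in CH2Cl2 at 0 °C gives the 2-[(R)-nerolidyl]vinamidinium chloride F11. Brief treatment with aqueous K2CO3 hydrolyses one terminus to 10.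

Further compounds
F1 | step 12 | 4-bromo-1,2-bis(methoxymethoxy)benzene | COCOc1ccc(Br)cc1OCOC
F2 | step 12 | 1,2-bis(methoxymethoxy)-4-[(R)-nerolidyl]benzene | C=C[C@@](C)(CC/C=C(\C)CCC=C(C)C)c1ccc(OCOC)c(OCOC)c1
F3 | step 12 | {2,3-bis(methoxymethoxy)-5-[(R)-nerolidyl]phenyl}boronic acid | C=C[C@@](C)(CC/C=C(\C)CCC=C(C)C)c1cc(OCOC)c(OCOC)c(B(O)O)c1
F4 | step 12 | 1,2-bis(methoxymethoxy)-3-{2-(methoxymethoxy)-3-[(S)-nerolidyl]phenoxy}-5-[(R)-nerolidyl]benzene | C=C[C@@](C)(CC/C=C(\C)CCC=C(C)C)c1cc(OCOC)c(OCOC)c(Oc2cccc([C@](C)(C=C)CC/C=C(\C)CCC=C(C)C)c2OCOC)c1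
F5 | step 7 | 1-[2-(methoxymethoxy)phenyl]ethanone | CC(=O)c1ccccc1OCOC
F6 | step 7 | (S)-1-[2-(methoxymethoxy)phenyl]ethanol | C[C@H](O)c1ccccc1OCOC
F7 | step 7 | (S)-1-[2-(methoxymethoxy)phenyl]ethyl N,N-diisopropylcarbamate | C[C@H](OC(=O)N(C(C)C)C(C)C)c1ccccc1OCOC
F8 | step 7 | 2-[(3E)-4,8-dimethylnona-3,7-dien-1-yl]-4,4,5,5-tetramethyl-1,3,2-dioxaborolane | CC1(C)OB(CC/C=C(\C)CCC=C(C)C)OC1(C)C
F9 | step 7 | 2-{(2S,5E)-2-[2-(methoxymethoxy)phenyl]-6,10-dimethylundeca-5,9-dien-2-yl}-4,4,5,5-tetramethyl-1,3,2-dioxaborolane | CC1(C)OB(OC1(C)C)[C@@](C)(c1ccccc1OCOC)CC/C=C(\C)CCC=C(C)C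
F10 | step 5 | (1E,3R,6E)-3-ethenyl-N,N,3,7,11-pentamethyldodeca-1,6,10-trien-1-amine | C=C[C@@](C)(CC/C=C(\C)CCC=C(C)C)/C=C/N(C)C
F11 | step 5 | 1,3-bis(dimethylamino)-2-[(R)-nerolidyl]trimethinium chloride | C=C[C@@](C)(CC/C=C(\C)CCC=C(C)C)/C(C=[N+](C)C)=C/N(C)C.[Cl-]
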